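**Remarks on the chemistry (made before the route)**

- Germacrane numbering is used for every compound, open-chain ones included: ring C1–C10; C11 on C7 with C12 and C13; C14 on C10; C15 on C4. TIPS = Si(i-Pr)3, TES = SiEt3.
- Correction of descriptors: the ring double bonds C1=C10 and C4=C5 are "ring-cis" (both ring carbons on the same side) but E by the sequence rules, because the CH2O carbon outranks the ring CH2. The C11=C7 bond of the macrocyclic ether, with C13 and C8 on the same side, is also E while O12 carries silicon and O13 carbon. It is "Z" only in the crotyl sense (ether CH2 cis to the γ-substituent).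
- The C7 descriptor is S in 27 and 28 and R from 29 onward. Only the priorities of the neighbours change; no bond at C7 is touched.
- Assumption: 1, 7, 11 and all reagents are commercially available. Compounds 13–15 are carried as C11 epimer mixtures, which converge in step 8.

## Structural features

The target is a germacranolide: a ten-membered carbocycle (C1–C10) with two ring-cis trisubstituted double bonds, C1=C10 and C4=C5, each carrying a primary allylic hydroxymethyl group (C14 on C10, C15 on C4). A trans-fused α-methylene-γ-butyrolactone spans C7 and C8 (C7–C11(=C13H2)–C12(=O)–O–C8). C6, C7 and C8 are contiguous stereocentres (6S,7R,8S): the tigloylated O6 is cis to the C11 branch on C7, and O8 is trans to it. Fragile groups are the α-methylene lactone (Michael acceptor), the tiglate (able to migrate to a free O8 or to deconjugate), the allylic alcohols and the geometry of the two ring alkenes. The real difficulty is closing the strained ten-membered ring while fixing C6 and C7 relative to C8 without disturbing either alkene. The key step exploits the fact that the C6 carbinol beside C7, which bears the C11=C13 propenyl unit, is the homoallylic alcohol that a [2,3]-Wittig shift leaves behind. The C6–C7 bond can therefore be made inside a thirteen-membered C6–O–C13 ether, whose C13–C11=C7 allyl unit delivers C11=C13 and the free O6–H in the same event.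

## Logic of the disconnections

33 to 32: the O14–Si and O15–Si bonds are cut (masking only). The two primary allylic alcohols would be oxidised together with C12, so they stay silylated to the end. The forward step needs a fluoride source that spares the α-methylene lactone and the ester.

32 to 29: the lactone C12–O8 bond and the C12 carbonyl are taken back to the C12/C8 diol. The exo-methylene lactone is the most electrophilic group and is made last; C12 as CH2OH is inert to strong base. The oxidant must take only the allylic C12–OH and then the lactol (30 and 31 lie on the way).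

29 to 28 to 27: the O8–Si and O12–Si bonds and the O6–acyl bond are cut. 27 has O6 as its only free hydroxyl, so the ester goes on unambiguously before O8 and O12 are released. This demands acylation of a hindered secondary allylic alcohol without deconjugating the acid, and cleavage of TES beside TIPS.

27 to 25: C6–C7 is cut, O6 is rejoined to C13 and the alkene moves from C11=C13 to C11=C7 (retro-[2,3]). The ten-membered ring, two stereocentres and the exo-methylene are traded for a thirteen-membered ether with one stereocentre. The forward step needs metalation at C6 only, a suprafacial shift, and face selection by C8.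

25 to 23: C3–C4 (sp3–sp2) is cut. Ring closure is placed at a bond that can be formed by cross-coupling with retention of the C4=C5 geometry, and a thirteen-membered ring closes far more easily than a ten-membered one. The forward step needs hydroboration of the terminal C2=C3 only (24) and high dilution.

23 to 22 and 4: the O–C13 ether bond is cut. This joins the C3–C13 part to the C4–C6/C15 part by SN2. The leaving group is put on C13 so that no alkoxide is generated beside the O8 silyl ether; the forward step must be SN2 and not SN2′.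

22 to 21 to 20 to 18: functional-group changes only (Br from OH, O8 silylated, O13 masked for a time as acetate). O13 (primary) and O8 (secondary) emerge from the same reduction and must be told apart; this demands primary-selective acylation.

18 to 17: O8 is rejoined to C13 as a lactone carbonyl. The butenolide ring forces C13 cis to C8, which is exactly the C11=C7 geometry the key step needs, without any stereoselective olefination. The forward step must be a clean 1,2-reduction.

17 to 16 to 14 to 13: the C11–C12 bond (aldol retron) and the C7=C11 unsaturation (sulfoxide-elimination retron) are removed. What remains is a simple α-sulfanyl lactone. The elimination must run into the ring.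

13 to 10 and 11: C7–C11 and O8–C13 are cut, giving a terminal epoxide and a two-carbon acid dianion. The forward step needs attack at the epoxide CH2 and lactonisation.

10 to 6 and 7: C9–C10 is cut. C8 comes from the chiral pool and the alkene geometry from an alkenyl nucleophile reacting with retention. The C8–O bond must never be broken.

6 to 5 to 4: C2=C3 is cut (methylenation retron) and C2 returns to the alcohol oxidation level.

4 to 2 to 1: C–I and C–H are removed across an alkyne (trans-hydroalumination retron). One building block, 4, then supplies both trisubstituted alkenes: directly as C15–C4–C5–C6 and, through 6, as C14–C10–C1–C2. Regiocontrol needs one free hydroxyl, hence monosilylation of the symmetric diol.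

## Other disconnections considered

Alternative 1: The cut is C8–C9 with C1–C6 re-formed, which contracts the ring on paper to the cyclohexenol A1. In A1 the carbinol carbon C6 carries the C7=C8 vinylsilane and the neighbouring ring carbon C1 carries the C10(=C9)–C14 propenyl unit, cis to each other. Forward, the potassium alkoxide of A1 (KH, 18-crown-6) would undergo an anionic oxy-Cope rearrangement to the enolate of the cyclodecadienone A2.
- In favour: the ten-membered ring arises by ring expansion, so no cyclisation under dilution is needed at all; this is better than the chosen plan, which must still close a thirteen-membered ring. The C4=C5 geometry is inherited from the cyclohexene. The silicon on C8 is a masked hydroxyl placed by chirality transfer. There is no competing site of deprotonation, so the regiochemistry of the sigmatropic step is more predictable than in the chosen plan.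
- Against: A2 has C6 as a ketone and C7 as a bare CH2, so neither C6 nor C7 is set. The whole C11–C13 unit must still be attached at C7, the ketone reduced with control, and the silyl group oxidised to O8 beside two trisubstituted alkenes. The C1=C10 geometry rests on a chair-versus-boat preference. A1 needs an enantiopure tertiary carbinol with a cis 1,2-relationship.
- Comparison: on structure, the chosen plan delivers O6–H, C7 and the C11=C13/C12 unit in one step, where this plan delivers the ring and C8 only. Mechanistically both are concerted and stereospecific. On step economy, the operations after A2 outweigh the saved macrocyclisation.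

Alternative 2: The cut is C3–C4. Forward, 9-BBN would hydroborate the terminal C2=C3 vinyl group of A3, and the C3 borane would couple with the C4 alkenyl iodide (Pd(dppf)Cl2, base) to close the ten-membered ring of A4.
- In favour: all three stereocentres and the trans lactone exist before ring closure, which secures the stereochemistry better than the chosen plan. No organolithium meets the silyl ethers. The coupling is the same reaction type the chosen route uses for its thirteen-membered ring, so it is equal in reliability of the bond-forming chemistry.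
- Against: direct closure of a ten-membered ring with two ring-cis trisubstituted alkenes and a trans-fused lactone is the least favourable ring size for such couplings; transannular strain lets intermolecular coupling and protodeboronation compete. The acyclic C6–C7–C8 triad with its alkenyl iodide needs several stereoselective steps. C11 is still CH2, so α-methylenation, exchange of the C6 silyl ether for the tiglate and desilylation follow.
- Comparison: the number of steps after ring closure is about equal (four). The chosen plan spends its effort on an unstrained thirteen-membered closure and lets a concerted shift do the contraction.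

Alternative 3: The cut is C2–C3. Forward, Ni(CO)4 (zerovalent nickel) would reductively couple the two primary allylic bromides of A5 to give A6.
- In favour: two like termini of the 1,5-diene are joined, both halves stem from one type of building block, the lactone and its stereocentres are in place, and no strong base is used. In convergence it is equal to or better than the chosen plan.
- Against: bis(allyl)nickel intermediates equilibrate syn and anti forms, so the ring-cis geometry of both trisubstituted alkenes is at risk. Coupling at the substituted allyl termini (C10, C4) would give vinyl-branched smaller rings. Ten-membered rings are disfavoured against twelve-membered and larger ones in this coupling. Ni(CO)4 is volatile and highly toxic. C11 methylenation and the exchange of the C6 ether for the tiglate remain.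
- Comparison: the chosen plan keeps every alkene geometry under stereospecific control (hydroalumination–iodination, coupling with retention, suprafacial shift), which this mechanism cannot promise. Step counts before and after ring closure are similar.

Key step: step 16

## Steps

Step 1
Reactants: 1 but-2-yne-1,4-diol
Product: 2 4-(TIPS-oxy)but-2-yn-1-ol
Conditions: NaH (1.0 equiv), THF, 0 °C to rt; i-Pr3SiCl (1.0 equiv)
Reagents that add atoms: chlorotriisopropylsilane, CC(C)[Si](Cl)(C(C)C)C(C)C
Why: Monosilylation of a symmetric diol through its sparingly soluble monosodium alkoxide (silyl ether formation); one hydroxyl stays free to direct step 2.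

Step 2
Reactants: 2 4-(TIPS-oxy)but-2-yn-1-ol
Product: 4 (2Z)-3-iodo-4-(TIPS-oxy)but-2-en-1-ol, via cyclic alkenylalanate 3 (not isolated)
Conditions: NaAlH2(OCH2CH2OMe)2, THF, 0 °C to rt; then I2, THF, −78 to 0 °C
Reagents that add atoms: iodine, [I][I]
Why: Hydroxyl-directed trans-hydroalumination of the propargylic alcohol puts aluminium on the distal alkyne carbon (five-membered alanate 3), and iodinolysis with retention gives the iodide cis to CH2OH. This fixes the ring-cis geometry of both future trisubstituted alkenes.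

Step 3
Reactants: 4 (2Z)-3-iodo-4-(TIPS-oxy)but-2-en-1-ol
Product: 5 (2Z)-3-iodo-4-(TIPS-oxy)but-2-enal
Conditions: MnO2, CH2Cl2, rt
Reagents that add atoms: none
Why: MnO2 oxidation of a primary allylic alcohol to the enal under neutral conditions, which keep the alkene geometry and the silyl ether.

Step 4
Reactants: 5 (2Z)-3-iodo-4-(TIPS-oxy)but-2-enal
Product: 6 (2Z)-2-iodo-1-(TIPS-oxy)penta-2,4-diene
Conditions: Ph3PCH3Br, KN(SiMe3)2, THF, −78 to 0 °C
Reagents that add atoms: methyltriphenylphosphonium bromide, C[P+](c1ccccc1)(c1ccccc1)c1ccccc1.[Br-]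
Why: Wittig methylenation with the unstabilised ylide; 1,2-addition to the aldehyde is faster than attack at the iodine-bearing carbon, and the C–I alkene geometry is not involved.

Step 5
Reactants: 6 (2Z)-2-iodo-1-(TIPS-oxy)penta-2,4-diene; 7 (2S)-2-(chloromethyl)oxirane
Product: 10 (2S)-2-[(2E)-2-(TIPS-oxymethyl)penta-2,4-dien-1-yl]oxirane, via dienyllithium 8 (not isolated), via chlorohydrin 9 (not isolated)
Conditions: t-BuLi (2 equiv), Et2O, −78 °C; 7, BF3·OEt2, −78 °C; then NaOH (aq), MeOH, 0 °C to rt
Reagents that add atoms: none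
Why: Iodine–lithium exchange with retention gives 8, whose BF3-promoted SN2 opening of the epoxide at its CH2 terminus forms C9–C10; hydroxide then closes chlorohydrin 9 to the new epoxide (intramolecular Williamson reaction). The C8–O bond is never broken, so C8 comes unchanged from 7.

Step 6
Reactants: 10 (2S)-2-[(2E)-2-(TIPS-oxymethyl)penta-2,4-dien-1-yl]oxirane; 11 (phenylsulfanyl)acetic acid
Product: 13 (3RS,5S)-3-(phenylsulfanyl)-5-[(2E)-2-(TIPS-oxymethyl)penta-2,4-dien-1-yl]oxolan-2-one, via hydroxy acid 12 (not isolated)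
Conditions: 11, LiN(i-Pr)2 (2.1 equiv), THF, 0 °C; then 10, 0 °C to rt; aq. HCl; TsOH (cat.), CH2Cl2, rt
Reagents that add atoms: none
Why: The carboxylic acid dianion opens the terminal epoxide at C7 (SN2) and the γ-hydroxy acid 12 lactonises under acid catalysis; C8 is again untouched.

Step 7
Reactants: 13 (3RS,5S)-3-(phenylsulfanyl)-5-[(2E)-2-(TIPS-oxymethyl)penta-2,4-dien-1-yl]oxolan-2-one
Product: 14 (3RS,5S)-3-(hydroxymethyl)-3-(phenylsulfanyl)-5-[(2E)-2-(TIPS-oxymethyl)penta-2,4-dien-1-yl]oxolan-2-one
Conditions: LiN(i-Pr)2, THF, −78 °C; CH2O (monomer in THF), −78 to −40 °C; AcOH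
Reagents that add atoms: formaldehyde, C=O
Why: Aldol addition of the sulfur-stabilised lactone enolate to formaldehyde attaches C12 to C11; the new quaternary centre is destroyed in step 8.

Step 8
Reactants: 14 (3RS,5S)-3-(hydroxymethyl)-3-(phenylsulfanyl)-5-[(2E)-2-(TIPS-oxymethyl)penta-2,4-dien-1-yl]oxolan-2-one
Product: 16 (5S)-3-(hydroxymethyl)-5-[(2E)-2-(TIPS-oxymethyl)penta-2,4-dien-1-yl]furan-2(5H)-one, via sulfoxide 15 (not isolated)
Conditions: mCPBA (1.0 equiv), CH2Cl2, −78 °C; then CaCO3, PhMe, 100 °C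
Reagents that add atoms: none
Why: Sulfide oxidation at −78 °C is much faster than alkene epoxidation. Thermal syn-elimination of the sulfoxide runs toward C7 and not toward the carbinol carbon C12, giving the endocyclic butenolide.

Step 9
Reactants: 16 (5S)-3-(hydroxymethyl)-5-[(2E)-2-(TIPS-oxymethyl)penta-2,4-dien-1-yl]furan-2(5H)-one
Product: 17 (5S)-3-(TES-oxymethyl)-5-[(2E)-2-(TIPS-oxymethyl)penta-2,4-dien-1-yl]furan-2(5H)-one
Conditions: Et3SiCl, imidazole, CH2Cl2, 0 °C
Reagents that add atoms: chlorotriethylsilane, CC[Si](Cl)(CC)CC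
Why: Silylation of the primary allylic alcohol; imidazole is too weak a base to epimerise the γ-position of the butenolide.

Step 10
Reactants: 17 (5S)-3-(TES-oxymethyl)-5-[(2E)-2-(TIPS-oxymethyl)penta-2,4-dien-1-yl]furan-2(5H)-one
Product: 18 (2E,4S,6E)-2-(TES-oxymethyl)-6-(TIPS-oxymethyl)nona-2,6,8-triene-1,4-diol
Conditions: i-Bu2AlH (3 equiv), CH2Cl2, −78 to 0 °C
Reagents that add atoms: none
Why: 1,2-Reduction of the butenolide to the ene-1,4-diol. Because C13 and O8 sat in one ring, C13 ends cis to C8, which sets the C11=C7 geometry needed in step 16.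

Step 11
Reactants: 18 (2E,4S,6E)-2-(TES-oxymethyl)-6-(TIPS-oxymethyl)nona-2,6,8-triene-1,4-diol
Product: 20 (2E,4S,6E)-4-(TES-oxy)-2-(TES-oxymethyl)-6-(TIPS-oxymethyl)nona-2,6,8-trien-1-yl acetate, via monoacetate 19 (not isolated)
Conditions: AcCl (1.05 equiv), 2,4,6-collidine, CH2Cl2, −78 °C; then Et3SiOTf, −78 to −40 °C
Reagents that add atoms: acetyl chloride, CC(Cl)=O; triethylsilyl trifluoromethanesulfonate, CC[Si](CC)(CC)OS(=O)(=O)C(F)(F)F
Why: Acetyl chloride with collidine at −78 °C acylates the primary O13 in preference to the secondary O8; the silyl triflate then caps O8 in the same flask.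

Step 12
Reactants: 20 (2E,4S,6E)-4-(TES-oxy)-2-(TES-oxymethyl)-6-(TIPS-oxymethyl)nona-2,6,8-trien-1-yl acetate
Product: 21 (2E,4S,6E)-4-(TES-oxy)-2-(TES-oxymethyl)-6-(TIPS-oxymethyl)nona-2,6,8-trien-1-ol
Conditions: i-Bu2AlH (2.2 equiv), CH2Cl2, −78 °C
Reagents that add atoms: none
Why: Reductive cleavage of the acetate; unlike basic methanolysis it leaves the triethylsilyl ethers untouched.

Step 13
Reactants: 21 (2E,4S,6E)-4-(TES-oxy)-2-(TES-oxymethyl)-6-(TIPS-oxymethyl)nona-2,6,8-trien-1-ol
Product: 22 (2Z,4S,6E)-1-bromo-4-(TES-oxy)-2-(TES-oxymethyl)-6-(TIPS-oxymethyl)nona-2,6,8-triene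
Conditions: CBr4, PPh3, 2,6-lutidine, CH2Cl2, −30 °C
Reagents that add atoms: tetrabromomethane, BrC(Br)(Br)Br
Why: Appel bromination of the primary allylic alcohol at low temperature, buffered to protect the silyl ethers. The geometry is unchanged; the descriptor becomes Z only because bromine outranks oxygen.

Step 14
Reactants: 22 (2Z,4S,6E)-1-bromo-4-(TES-oxy)-2-(TES-oxymethyl)-6-(TIPS-oxymethyl)nona-2,6,8-triene; 4 (2Z)-3-iodo-4-(TIPS-oxy)but-2-en-1-ol
Product: 23 (2E,4S,6E)-1-{[(2Z)-3-iodo-4-(TIPS-oxy)but-2-en-1-yl]oxy}-4-(TES-oxy)-2-(TES-oxymethyl)-6-(TIPS-oxymethyl)nona-2,6,8-triene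
Conditions: 4, NaH, THF, 0 °C; then 22, Bu4NI (cat.), 0 °C to rt
Reagents that add atoms: none
Why: Williamson ether synthesis (SN2 at the primary allylic bromide; C7 is too hindered for SN2′). The alkoxide is formed on 4, whose silyl ether is trans to the alkoxide carbon, so no alkoxide sits beside a silyl group that could migrate.

Step 15
Reactants: 23 (2E,4S,6E)-1-{[(2Z)-3-iodo-4-(TIPS-oxy)but-2-en-1-yl]oxy}-4-(TES-oxy)-2-(TES-oxymethyl)-6-(TIPS-oxymethyl)nona-2,6,8-triene
Product: 25 (3E,5S,7E,11E)-5-(TES-oxy)-3-(TES-oxymethyl)-7,11-bis(TIPS-oxymethyl)-1-oxacyclotrideca-3,7,11-triene, the thirteen-membered C6–O–C13 ether, via alkylborane 24 (not isolated)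
Conditions: 9-BBN dimer, THF, 0 °C to rt; then slow addition to Pd(dppf)Cl2, AsPh3, Cs2CO3, DMF/THF/H2O, rt (high dilution)
Reagents that add atoms: none
Why: 9-BBN adds only to the terminal C2=C3 of the diene (boron on C3); the trisubstituted alkenes are inert. Intramolecular B-alkyl Suzuki–Miyaura coupling then forms C3–C4 with retention at the alkenyl iodide and closes the thirteen-membered ring.

Step 16
Reactants: 25 (3E,5S,7E,11E)-5-(TES-oxy)-3-(TES-oxymethyl)-7,11-bis(TIPS-oxymethyl)-1-oxacyclotrideca-3,7,11-triene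
Product: 27 (1S,2E,6E,9S,10S)-9-(TES-oxy)-10-[3-(TES-oxy)prop-1-en-2-yl]-3,7-bis(TIPS-oxymethyl)cyclodeca-2,6-dien-1-ol, the ten-membered C6 alcohol, via C6-lithiated ether 26 (not isolated)
Conditions: n-BuLi, THF, −78 to −30 °C; AcOH, −78 °C
Reagents that add atoms: none
Why: n-BuLi removes a proton from C6, the ether α-carbon allylic to C4=C5, to give 26; the lithiated carbon then bonds to C7 across the C13–C11=C7 allyl unit in a concerted suprafacial [2,3]-sigmatropic (Wittig) shift through a five-membered envelope, which breaks O–C13, creates C11=C13 and leaves the C6 alkoxide. The closest known reaction type is the transannular [2,3]-Wittig ring contraction of thirteen-membered diallylic ethers to ten-membered cyclodecadienols. The ten-membered ring is thus closed by transannular C6–C7 bond formation inside the existing macrocycle (contraction by three atoms), not by an end-to-end cyclisation. For C7, allylic 1,3-strain holds H8 in the plane of C11=C7 facing C13, so C9 and the silyloxy group lie on opposite faces; C6 is tied to C9 through the ring and must arrive on the C9 face, anti to O8, which gives the required configuration. For C6, with the ether CH2 cis to C8 the envelope places C5 exo, the arrangement that lets the C5-to-C9 tether span; this is the syn (erythro) mode and puts O6 and the C11 branch cis on the new ring. The step needs metalation at C6 and not at C13 or at a silyloxymethyl carbon: C6 adjoins an unsubstituted sp2 CH, whereas C13 is crowded by C12, by the cis C8 branch and by two silyl ethers; silyl ether oxygens are poor ligands for lithium; and a C13 anion could rearrange only by attacking the fully substituted C4. Low temperature and a cold acid quench limit 1,4-elimination of the C15 silyloxy group and migration of the C8 silyl group to the new alkoxide.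

Step 17
Reactants: 27 (1S,2E,6E,9S,10S)-9-(TES-oxy)-10-[3-(TES-oxy)prop-1-en-2-yl]-3,7-bis(TIPS-oxymethyl)cyclodeca-2,6-dien-1-ol
Product: 28 (1S,2E,6E,9S,10S)-9-(TES-oxy)-10-[3-(TES-oxy)prop-1-en-2-yl]-3,7-bis(TIPS-oxymethyl)cyclodeca-2,6-dien-1-yl (2E)-2-methylbut-2-enoate
Conditions: (E)-MeCH=C(Me)CO2H, 2,4,6-Cl3C6H2COCl, Et3N, PhMe, rt; then 27, DMAP, PhMe, rt to 40 °C
Reagents that add atoms: (2E)-2-methylbut-2-enoic acid, C/C=C(\C)C(O)=O
Why: Yamaguchi esterification through the mixed anhydride acylates the hindered secondary O6, the only free hydroxyl, and avoids the ketene pathway that can deconjugate the acid.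

Step 18
Reactants: 28 (1S,2E,6E,9S,10S)-9-(TES-oxy)-10-[3-(TES-oxy)prop-1-en-2-yl]-3,7-bis(TIPS-oxymethyl)cyclodeca-2,6-dien-1-yl (2E)-2-methylbut-2-enoate
Product: 29 (1S,2E,6E,9S,10R)-9-hydroxy-10-(3-hydroxyprop-1-en-2-yl)-3,7-bis(TIPS-oxymethyl)cyclodeca-2,6-dien-1-yl (2E)-2-methylbut-2-enoate
Conditions: PPTS, MeOH/CH2Cl2, 0 °C
Reagents that add atoms: none
Why: Mild acid methanolysis removes both triethylsilyl ethers while the much more robust triisopropylsilyl ethers stay; mild acid also keeps the tiglate on O6.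

Step 19
Reactants: 29 (1S,2E,6E,9S,10R)-9-hydroxy-10-(3-hydroxyprop-1-en-2-yl)-3,7-bis(TIPS-oxymethyl)cyclodeca-2,6-dien-1-yl (2E)-2-methylbut-2-enoate
Product: 32 (6S,7R,8S)-6-[(2E)-2-methylbut-2-enoyloxy]-14,15-bis(TIPS-oxy)germacra-1(10)E,4E,11(13)-trien-12,8-olide, via hydroxy enal 30 (not isolated), via lactol 31 (not isolated)
Conditions: MnO2 (excess), CH2Cl2, rt
Reagents that add atoms: none
Why: MnO2 oxidises only the allylic primary C12–OH (O8–H is not allylic); the enal closes to the lactol with O8, and this allylic hemiacetal is oxidised on to the α-methylene lactone (oxidative lactonisation).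

Step 20
Reactants: 32 (6S,7R,8S)-6-[(2E)-2-methylbut-2-enoyloxy]-14,15-bis(TIPS-oxy)germacra-1(10)E,4E,11(13)-trien-12,8-olide
Product: 33 (6S,7R,8S)-14,15-dihydroxy-6-[(2E)-2-methylbut-2-enoyloxy]germacra-1(10)E,4E,11(13)-trien-12,8-olide (CNP0275462.1)
Conditions: HF·pyridine, pyridine, THF, 0 °C to rt
Reagents that add atoms: none
Why: Buffered fluoride cleaves the two primary silyl ethers without touching the ester or the α-methylene lactone.

## Compound list

1 | but-2-yne-1,4-diol | OCC#CCO | starting material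
2 | 4-(TIPS-oxy)but-2-yn-1-ol | OCC#CCO[Si](C(C)C)(C(C)C)C(C)C | intermediate
3 | sodium cyclic alkenylalanate (1,2-oxaaluminole with Al on the carbon bearing CH2OTIPS and two 2-methoxyethoxy ligands) | [Na+].COCCO[Al-]1(OCCOC)OC/C=C1/CO[Si](C(C)C)(C(C)C)C(C)C | intermediate
4 | (2Z)-3-iodo-4-(TIPS-oxy)but-2-en-1-ol | OC/C=C(\I)CO[Si](C(C)C)(C(C)C)C(C)C | intermediate
5 | (2Z)-3-iodo-4-(TIPS-oxy)but-2-enal | O=C/C=C(\I)CO[Si](C(C)C)(C(C)C)C(C)C | intermediate
6 | (2Z)-2-iodo-1-(TIPS-oxy)penta-2,4-diene | C=C/C=C(\I)CO[Si](C(C)C)(C(C)C)C(C)C | intermediate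
7 | (2S)-2-(chloromethyl)oxirane | ClC[C@@H]1CO1 | starting material
8 | (2E)-1-(TIPS-oxy)penta-2,4-dien-2-yllithium | [Li]/C(CO[Si](C(C)C)(C(C)C)C(C)C)=C\C=C | intermediate
9 | (2S,4E)-1-chloro-4-(TIPS-oxymethyl)hepta-4,6-dien-2-ol | C=C/C=C(CO[Si](C(C)C)(C(C)C)C(C)C)\C[C@H](O)CCl | intermediate
10 | (2S)-2-[(2E)-2-(TIPS-oxymethyl)penta-2,4-dien-1-yl]oxirane | C=C/C=C(CO[Si](C(C)C)(C(C)C)C(C)C)\C[C@H]1CO1 | intermediate
11 | (phenylsulfanyl)acetic acid | OC(=O)CSc1ccccc1 | starting material
12 | (4S,6E)-4-hydroxy-2-(phenylsulfanyl)-6-(TIPS-oxymethyl)nona-6,8-dienoic acid | OC(=O)C(Sc1ccccc1)C[C@@H](O)C/C(CO[Si](C(C)C)(C(C)C)C(C)C)=C\C=C | intermediate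
13 | (3RS,5S)-3-(phenylsulfanyl)-5-[(2E)-2-(TIPS-oxymethyl)penta-2,4-dien-1-yl]oxolan-2-one | C=C/C=C(CO[Si](C(C)C)(C(C)C)C(C)C)\C[C@H]1CC(Sc2ccccc2)C(=O)O1 | intermediate
14 | (3RS,5S)-3-(hydroxymethyl)-3-(phenylsulfanyl)-5-[(2E)-2-(TIPS-oxymethyl)penta-2,4-dien-1-yl]oxolan-2-one | C=C/C=C(CO[Si](C(C)C)(C(C)C)C(C)C)\C[C@H]1CC(CO)(Sc2ccccc2)C(=O)O1 | intermediate
15 | (3RS,5S)-3-(benzenesulfinyl)-3-(hydroxymethyl)-5-[(2E)-2-(TIPS-oxymethyl)penta-2,4-dien-1-yl]oxolan-2-one | C=C/C=C(CO[Si](C(C)C)(C(C)C)C(C)C)\C[C@H]1CC(CO)(S(=O)c2ccccc2)C(=O)O1 | intermediate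
16 | (5S)-3-(hydroxymethyl)-5-[(2E)-2-(TIPS-oxymethyl)penta-2,4-dien-1-yl]furan-2(5H)-one | C=C/C=C(CO[Si](C(C)C)(C(C)C)C(C)C)\C[C@H]1C=C(CO)C(=O)O1 | intermediate
17 | (5S)-3-(TES-oxymethyl)-5-[(2E)-2-(TIPS-oxymethyl)penta-2,4-dien-1-yl]furan-2(5H)-one | C=C/C=C(CO[Si](C(C)C)(C(C)C)C(C)C)\C[C@H]1C=C(CO[Si](CC)(CC)CC)C(=O)O1 | intermediate
18 | (2E,4S,6E)-2-(TES-oxymethyl)-6-(TIPS-oxymethyl)nona-2,6,8-triene-1,4-diol | OC/C(CO[Si](CC)(CC)CC)=C\[C@@H](O)C/C(CO[Si](C(C)C)(C(C)C)C(C)C)=C\C=C | intermediate
19 | (2E,4S,6E)-4-hydroxy-2-(TES-oxymethyl)-6-(TIPS-oxymethyl)nona-2,6,8-trien-1-yl acetate | CC(=O)OC/C(CO[Si](CC)(CC)CC)=C\[C@@H](O)C/C(CO[Si](C(C)C)(C(C)C)C(C)C)=C\C=C | intermediate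
20 | (2E,4S,6E)-4-(TES-oxy)-2-(TES-oxymethyl)-6-(TIPS-oxymethyl)nona-2,6,8-trien-1-yl acetate | CC(=O)OC/C(CO[Si](CC)(CC)CC)=C\[C@@H](O[Si](CC)(CC)CC)C/C(CO[Si](C(C)C)(C(C)C)C(C)C)=C\C=C | intermediate
21 | (2E,4S,6E)-4-(TES-oxy)-2-(TES-oxymethyl)-6-(TIPS-oxymethyl)nona-2,6,8-trien-1-ol | OC/C(CO[Si](CC)(CC)CC)=C\[C@@H](O[Si](CC)(CC)CC)C/C(CO[Si](C(C)C)(C(C)C)C(C)C)=C\C=C | intermediate
22 | (2Z,4S,6E)-1-bromo-4-(TES-oxy)-2-(TES-oxymethyl)-6-(TIPS-oxymethyl)nona-2,6,8-triene | BrC/C(CO[Si](CC)(CC)CC)=C\[C@@H](O[Si](CC)(CC)CC)C/C(CO[Si](C(C)C)(C(C)C)C(C)C)=C\C=C | intermediate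
23 | (2E,4S,6E)-1-{[(2Z)-3-iodo-4-(TIPS-oxy)but-2-en-1-yl]oxy}-4-(TES-oxy)-2-(TES-oxymethyl)-6-(TIPS-oxymethyl)nona-2,6,8-triene | I/C(CO[Si](C(C)C)(C(C)C)C(C)C)=C\COC/C(CO[Si](CC)(CC)CC)=C\[C@@H](O[Si](CC)(CC)CC)C/C(CO[Si](C(C)C)(C(C)C)C(C)C)=C\C=C | intermediate
24 | 9-[(3E,6S,7E)-9-{[(2Z)-3-iodo-4-(TIPS-oxy)but-2-en-1-yl]oxy}-6-(TES-oxy)-8-(TES-oxymethyl)-4-(TIPS-oxymethyl)nona-3,7-dien-1-yl]-9-borabicyclo[3.3.1]nonane | I/C(CO[Si](C(C)C)(C(C)C)C(C)C)=C\COC/C(CO[Si](CC)(CC)CC)=C\[C@@H](O[Si](CC)(CC)CC)C/C(CO[Si](C(C)C)(C(C)C)C(C)C)=C\CCB1C2CCCC1CCC2 | intermediate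
25 | (3E,5S,7E,11E)-5-(TES-oxy)-3-(TES-oxymethyl)-7,11-bis(TIPS-oxymethyl)-1-oxacyclotrideca-3,7,11-triene | O1C/C(CO[Si](CC)(CC)CC)=C\[C@@H](O[Si](CC)(CC)CC)C/C(CO[Si](C(C)C)(C(C)C)C(C)C)=C\CC/C(CO[Si](C(C)C)(C(C)C)C(C)C)=C\C1 | intermediate
26 | C6-lithio derivative of 25 (lithium on the ring carbon between O and C5) | O1C/C(CO[Si](CC)(CC)CC)=C\[C@@H](O[Si](CC)(CC)CC)C/C(CO[Si](C(C)C)(C(C)C)C(C)C)=C\CC/C(CO[Si](C(C)C)(C(C)C)C(C)C)=C\C1[Li] | intermediate
27 | (1S,2E,6E,9S,10S)-9-(TES-oxy)-10-[3-(TES-oxy)prop-1-en-2-yl]-3,7-bis(TIPS-oxymethyl)cyclodeca-2,6-dien-1-ol | C=C(CO[Si](CC)(CC)CC)[C@@H]1[C@@H](O[Si](CC)(CC)CC)C/C(CO[Si](C(C)C)(C(C)C)C(C)C)=C\CC/C(CO[Si](C(C)C)(C(C)C)C(C)C)=C\[C@@H]1O | intermediate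
28 | (1S,2E,6E,9S,10S)-9-(TES-oxy)-10-[3-(TES-oxy)prop-1-en-2-yl]-3,7-bis(TIPS-oxymethyl)cyclodeca-2,6-dien-1-yl (2E)-2-methylbut-2-enoate | C=C(CO[Si](CC)(CC)CC)[C@@H]1[C@@H](O[Si](CC)(CC)CC)C/C(CO[Si](C(C)C)(C(C)C)C(C)C)=C\CC/C(CO[Si](C(C)C)(C(C)C)C(C)C)=C\[C@@H]1OC(=O)/C(C)=C/C | intermediate
29 | (1S,2E,6E,9S,10R)-9-hydroxy-10-(3-hydroxyprop-1-en-2-yl)-3,7-bis(TIPS-oxymethyl)cyclodeca-2,6-dien-1-yl (2E)-2-methylbut-2-enoate | C=C(CO)[C@@H]1[C@@H](O)C/C(CO[Si](C(C)C)(C(C)C)C(C)C)=C\CC/C(CO[Si](C(C)C)(C(C)C)C(C)C)=C\[C@@H]1OC(=O)/C(C)=C/C | intermediate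
30 | (1S,2E,6E,9S,10R)-9-hydroxy-10-(3-oxoprop-1-en-2-yl)-3,7-bis(TIPS-oxymethyl)cyclodeca-2,6-dien-1-yl (2E)-2-methylbut-2-enoate | C=C(C=O)[C@@H]1[C@@H](O)C/C(CO[Si](C(C)C)(C(C)C)C(C)C)=C\CC/C(CO[Si](C(C)C)(C(C)C)C(C)C)=C\[C@@H]1OC(=O)/C(C)=C/C | intermediate
31 | (6S,7R,8S,12RS)-12-hydroxy-6-[(2E)-2-methylbut-2-enoyloxy]-14,15-bis(TIPS-oxy)-8,12-epoxygermacra-1(10)E,4E,11(13)-triene (lactol) | C=C1C(O)O[C@H]2C/C(CO[Si](C(C)C)(C(C)C)C(C)C)=C\CC/C(CO[Si](C(C)C)(C(C)C)C(C)C)=C\[C@H](OC(=O)/C(C)=C/C)[C@H]12 | intermediate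
32 | (6S,7R,8S)-6-[(2E)-2-methylbut-2-enoyloxy]-14,15-bis(TIPS-oxy)germacra-1(10)E,4E,11(13)-trien-12,8-olide | C=C1C(=O)O[C@H]2C/C(CO[Si](C(C)C)(C(C)C)C(C)C)=C\CC/C(CO[Si](C(C)C)(C(C)C)C(C)C)=C\[C@H](OC(=O)/C(C)=C/C)[C@H]12 | intermediate
33 | (6S,7R,8S)-14,15-dihydroxy-6-[(2E)-2-methylbut-2-enoyloxy]germacra-1(10)E,4E,11(13)-trien-12,8-olide (CNP0275462.1) | C=C1C(=O)O[C@H]2C/C(CO)=C\CC/C(CO)=C\[C@H](OC(=O)/C(C)=C/C)[C@H]12 | target

## Step count and least certain steps

Total step count: 20. Longest linear sequence: 20 steps (1 to 33); the only branch is the second use of 4 in step 14.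

**Step 16 (key step).** What may go wrong: metalation at C13 or at a silyloxymethyl carbon instead of C6; 1,4-elimination of the C15 silyloxy group from the C6 allyl anion; a [1,2]-shift; and migration of the C8 silyl group to the new C6 alkoxide before the quench. The cause is that five allylic O–CH2 groups of similar acidity are present and the intermediate is a delocalised anion with a leaving group in the 4-position. Fallback (sets out from 21 and 5, comes back at 28): 9-BBN hydroborates the terminal vinyl group of 21 to the alkylborane F1, which is coupled with 5 (Pd(dppf)Cl2, AsPh3, Cs2CO3) to the hydroxy enal F2. Appel bromination gives the bromo enal F3. CrCl2 in THF at high dilution (intramolecular Nozaki–Hiyama allylation) then joins C7 to the C6 aldehyde carbon with allylic transposition, making the same bond and the same C11=C13 alkene as step 16. This addition is expected to favour the anti adduct, the C6-epimeric alcohol F4. Mitsunobu esterification of F4 with (2E)-2-methylbut-2-enoic acid (PPh3, diisopropyl azodicarboxylate) inverts C6 and gives 28; any 27 formed goes on through step 17.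

**Step 15.** What may go wrong: intermolecular coupling in place of ring closure, incomplete or unselective hydroboration of the diene, or protodeboronation, because the ring closure is entropically slow and the iodide is hindered. Fallback (sets out from 20 and 4, comes back at 25): the ring is closed at the ether bond instead. 20 is hydroborated to the alkylborane F5 and coupled intermolecularly with 4 to the hydroxy acetate F6. MsCl/Et3N then LiCl gives the chloro acetate F7, and i-Bu2AlH at −78 °C gives the chloro alcohol F8. EtMgBr in THF/HMPA at high dilution closes the thirteen-membered ether 25 by intramolecular Williamson reaction; the magnesium alkoxide is chosen to hold the C8 silyl group in place.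

**Step 5.** What may go wrong: loss of 8 before it meets the epoxide, by β-elimination of the silyloxide or by migration of silicon from oxygen to carbon, and addition of t-BuLi to the diene. Fallback (sets out from 6, comes back at 10): Bu4NF removes the silyl group to give (2Z)-2-iodopenta-2,4-dien-1-ol F9. Three equivalents of t-BuLi make its O,C-dilithio form, in which the alkoxide can neither leave nor pass silicon on. Opening of 7 with BF3·OEt2 and closure with NaOH as in step 5 give the epoxy alcohol F10, which is silylated (i-Pr3SiCl, imidazole) to 10.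

**Step 8.** What may go wrong: thermal dimerisation of the diene at the temperature the sulfoxide needs, or addition of the sulfenic acid by-product to the diene. Fallback (sets out from 10, comes back at 16): a selenoxide route that eliminates at room temperature. 10 is opened with the dianion of acetic acid (AcOH, 2 LiN(i-Pr)2) and lactonised to the lactone F11. LiN(i-Pr)2 then PhSeBr gives the α-phenylselanyl lactone F12, and LiN(i-Pr)2 then CH2O gives the hydroxymethyl selenide F13. NaIO4 with NaHCO3 in THF/MeOH/H2O at 0 °C to rt oxidises selenium and the syn-elimination gives 16.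

## Further compounds

F1 | step 16 | B-alkyl-9-borabicyclo[3.3.1]nonane from 21 (boron on C3) | OC/C(CO[Si](CC)(CC)CC)=C\[C@@H](O[Si](CC)(CC)CC)C/C(CO[Si](C(C)C)(C(C)C)C(C)C)=C\CCB1C2CCCC1CCC2
F2 | step 16 | hydroxy enal (C13–OH, C6 aldehyde, C3–C4 formed) | OC/C(CO[Si](CC)(CC)CC)=C\[C@@H](O[Si](CC)(CC)CC)C/C(CO[Si](C(C)C)(C(C)C)C(C)C)=C\CC/C(CO[Si](C(C)C)(C(C)C)C(C)C)=C\C=O
F3 | step 16 | bromo enal (C13–Br, C6 aldehyde) | BrC/C(CO[Si](CC)(CC)CC)=C\[C@@H](O[Si](CC)(CC)CC)C/C(CO[Si](C(C)C)(C(C)C)C(C)C)=C\CC/C(CO[Si](C(C)C)(C(C)C)C(C)C)=C\C=O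
F4 | step 16 | C6 epimer of 27 | C=C(CO[Si](CC)(CC)CC)[C@@H]1[C@@H](O[Si](CC)(CC)CC)C/C(CO[Si](C(C)C)(C(C)C)C(C)C)=C\CC/C(CO[Si](C(C)C)(C(C)C)C(C)C)=C\[C@H]1O
F5 | step 15 | B-alkyl-9-borabicyclo[3.3.1]nonane from 20 (boron on C3) | CC(=O)OC/C(CO[Si](CC)(CC)CC)=C\[C@@H](O[Si](CC)(CC)CC)C/C(CO[Si](C(C)C)(C(C)C)C(C)C)=C\CCB1C2CCCC1CCC2
F6 | step 15 | hydroxy acetate (C13–OAc, C6–OH, C3–C4 formed) | CC(=O)OC/C(CO[Si](CC)(CC)CC)=C\[C@@H](O[Si](CC)(CC)CC)C/C(CO[Si](C(C)C)(C(C)C)C(C)C)=C\CC/C(CO[Si](C(C)C)(C(C)C)C(C)C)=C\CO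
F7 | step 15 | chloro acetate (C13–OAc, C6–Cl) | CC(=O)OC/C(CO[Si](CC)(CC)CC)=C\[C@@H](O[Si](CC)(CC)CC)C/C(CO[Si](C(C)C)(C(C)C)C(C)C)=C\CC/C(CO[Si](C(C)C)(C(C)C)C(C)C)=C\CCl
F8 | step 15 | chloro alcohol (C13–OH, C6–Cl) | OC/C(CO[Si](CC)(CC)CC)=C\[C@@H](O[Si](CC)(CC)CC)C/C(CO[Si](C(C)C)(C(C)C)C(C)C)=C\CC/C(CO[Si](C(C)C)(C(C)C)C(C)C)=C\CCl
F9 | step 5 | (2Z)-2-iodopenta-2,4-dien-1-ol | C=C/C=C(\I)CO
F10 | step 5 | (2E)-2-{[(2S)-oxiran-2-yl]methyl}penta-2,4-dien-1-ol | C=C/C=C(CO)\C[C@H]1CO1
F11 | step 8 | (5R)-5-[(2E)-2-(TIPS-oxymethyl)penta-2,4-dien-1-yl]oxolan-2-one | C=C/C=C(CO[Si](C(C)C)(C(C)C)C(C)C)\C[C@H]1CCC(=O)O1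
F12 | step 8 | (3RS,5S)-3-(phenylselanyl)-5-[(2E)-2-(TIPS-oxymethyl)penta-2,4-dien-1-yl]oxolan-2-one | C=C/C=C(CO[Si](C(C)C)(C(C)C)C(C)C)\C[C@H]1CC([Se]c2ccccc2)C(=O)O1
F13 | step 8 | (3RS,5S)-3-(hydroxymethyl)-3-(phenylselanyl)-5-[(2E)-2-(TIPS-oxymethyl)penta-2,4-dien-1-yl]oxolan-2-one | C=C/C=C(CO[Si](C(C)C)(C(C)C)C(C)C)\C[C@H]1CC(CO)([Se]c2ccccc2)C(=O)O1
A1 | alternative 1 | cis-dialkenyl cyclohexenol: C6 carbinol with (E)-2-(benzyldimethylsilyl)vinyl, C1 with 3-(tert-butyldimethylsilyloxy)prop-1-en-2-yl (enantiomer shown assumes an E vinylsilane and a chair transition state) | O[C@@]1(/C=C/[Si](C)(C)Cc2ccccc2)C=C(CO[Si](C)(C)C(C)(C)C)CC[C@@H]1C(=C)CO[Si](C)(C)C(C)(C)C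
A2 | alternative 1 | cis,cis-cyclodecadienone with C6 ketone and benzyldimethylsilyl on C8 | O=C1/C=C(CO[Si](C)(C)C(C)(C)C)\CC/C=C(CO[Si](C)(C)C(C)(C)C)\C[C@H]([Si](C)(C)Cc2ccccc2)C1
A3 | alternative 2 | acyclic trans lactone with terminal C2=C3 vinyl group and C4 alkenyl iodide (C6 triethylsilyl ether) | C=C/C=C(CO[Si](C)(C)C(C)(C)C)\C[C@@H]1OC(=O)C[C@H]1[C@@H](O[Si](CC)(CC)CC)/C=C(\I)CO[Si](C)(C)C(C)(C)C
A4 | alternative 2 | ten-membered cis,cis-diene fused to the trans lactone (C6 triethylsilyl ether, C11 as CH2) | C1C(=O)O[C@H]2C/C(CO[Si](C)(C)C(C)(C)C)=C\CC/C(CO[Si](C)(C)C(C)(C)C)=C\[C@H](O[Si](CC)(CC)CC)[C@H]12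
A5 | alternative 3 | acyclic trans lactone with primary allylic bromides at C2 and C3 (C6 4-methoxybenzyl ether) | BrC/C=C(CO[Si](C)(C)C(C)(C)C)\C[C@@H]1OC(=O)C[C@H]1[C@@H](OCc2ccc(OC)cc2)/C=C(\CBr)CO[Si](C)(C)C(C)(C)C
A6 | alternative 3 | ten-membered cis,cis-diene fused to the trans lactone (C6 4-methoxybenzyl ether, C11 as CH2) | C1C(=O)O[C@H]2C/C(CO[Si](C)(C)C(C)(C)C)=C\CC/C(CO[Si](C)(C)C(C)(C)C)=C\[C@H](OCc3ccc(OC)cc3)[C@H]12
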